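The readings are calculated with made-up constants; scatter was added.

Amounts first: Wednesday's, Friday's and Sunday's charge the same X, D and Z, and they differ in when D or Z goes in.

| flask | X | D | Z | remark | time |
|---|---|---|---|---|---|
| larch | 5 mM | 3 equiv | 1.3 equiv | run made earlier |  |
| maple | 2.5 mM | 3 equiv | 1.3 equiv | run made earlier |  |
| Wednesday's | 5.0 mM | 3.00 equiv | 1.30 equiv (fed, over 40 s) | all else is in the flask from the start; the feed brings no volume worth counting | 3.0 min |
| Friday's | 5.0 mM | 3.00 equiv (fed, over 40 s) | 1.30 equiv | all else is in the flask from the start; the feed brings no volume worth counting | 3.0 min |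
| Sunday's | 5.0 mM | 3.00 equiv | 1.30 equiv | everything together at the start | 3.0 min |

- larch (time / s: J / %, X / %): 20.0: 10, 53; 40.0: 17, 38; 60.0: 27, 19; 80.0: 38, 5; 120: 51, 3
- maple (time / s: J / %, X / %): 10.0: 10, 22; 20.0: 19, 7; 40.0: 33, 0

(scatter of a reading: 2 percentage points)

1. the flask that comes out highest in amount of J, in percent of the X charged, or "all alike" when all lie within 1.5 percentage points (Wednesday's / Friday's / Sunday's / all alike)
2. J at the end, in percent of the X charged, Wednesday's
3. J at the end, in percent of the X charged, Friday's
4. J at the end, in percent of the X charged, Sunday's

- X is a solid; its amount is given per volume of the solution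
- reactions considered so far: G -> L; D + L -> J; Z + L -> E; X <-> G
- at the start none of X is in solution

X dissolves, G gives L, and D and Z compete for L. So I sought one number, the odds of J against E at the charged ratio: the selectivity factor times the ratio of D to Z. In larch, between 20.0 s and 80.0 s, X fell by 48 percentage points while J rose by 28 points. Taking cG and cL as steady there, I gave the difference to E, and the odds read 1.40. Maple read 1.50, close within the scatter. Even odds are the crossing, and the larch reading stands above it, so I reckoned J a share of 58.3%, my figure for Sunday's.

With L taken as formed steadily, I reckoned the mean share during the linear feed over 40 s at 75.5% for Wednesday's, where Z is fed, and at 37.5% for Friday's, where D is fed. The odds gave the order, but the gaps needed a second number: the 32.0% of the X charged that passes during the feed at the rate of fall read in larch. For fully reacted G, I reckoned 63.8% for Wednesday's and 51.7% for Friday's, so Wednesday's led in my reckoning.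

The forecast, above my figures, named Wednesday's with 66%, 56% and 61% for Wednesday's, Friday's and Sunday's: “Feeding Z keeps Z low during the first third of the flux”.

The flasks gave 61.6%, 51.9% and 57.0%, in that order.

    G → L (k = 0.0270 s⁻¹)
    D + L → J (k = 8400 M⁻¹ s⁻¹)
    Z + L → E (k = 15000 M⁻¹ s⁻¹)
    X ⇌ G, rate k4*(cs4 - [G]) while solid is left; crystals form when [G] > cs4 (solubility = 1.60 mM, k = 1.90 s⁻¹)

Wednesday's came highest, at 61.6%, with 2.17% of the X charged still standing as G. Over its first 40 s, the mean cD was 14.3 mM and the mean cZ 3.09 mM. Scaling the larch odds by those means gives 2.82, and in Wednesday's J over E at the end of the feed stood at 2.79.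

For the neighbour of Wednesday's charged with 0.750 equiv of D, the charged ratio scales my odds to 0.350, below the crossing, and the same reckoning gives 32.7%. That neighbour gave 31.1%.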